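**Retrosynthetic overview**
1. Sanggenone H (10) ⇐ bis-TIPS ether 9, by buffered fluoride so that no phenoxide forms and C2 is not racemised.
2. 9 ⇐ C2–C1′ disconnection: Rh/(S)-BINAP enantioselective, dearomatising 1,4-arylation of the benzo-γ-pyrone ring of chromone 3 (TMSCl-activated) by the arylzinc made from bromochromene 8. This joins the two halves and sets C2 in one step.
3. 3 ⇐ one-carbon annulation that breaks the mirror symmetry of 4-O-silyl phloroacetophenone 2 (from 1).
4. 8 ⇐ aromatic propargyl Claisen/oxa-6π cascade of ether 7, made from 4-bromoresorcinol (4) and 3-chloro-3-methylbut-1-yne (6).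
5. Ring order: ring A is bought; ring C (pyranone) is built on A; the dimethylpyran is built on ring B; the two bicycles are coupled last, which saturates ring C.

Assumption: the stereocentre in the SMILES is (2S) by CIP analysis (O1 > C1′ > C3 > H); compounds 1, 4, 6 and all reagents are purchased.

**Route**

Step 1
Reactants: 1, 2,4,6-trihydroxyacetophenone (phloroacetophenone, dried)
Product: 2, 1-[2,6-dihydroxy-4-(triisopropylsilyloxy)phenyl]ethanone
Conditions: TIPSCl (1.05 equiv), imidazole (2.2 equiv), DMF, 0 °C → rt
Reagents that add atoms: TIPSCl, CC(C)[Si](Cl)(C(C)C)C(C)C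
Why: Sterically controlled O-silylation; the 4-OH is the most acidic and the only unhindered, non-chelated hydroxyl, so the bulky silyl chloride leaves the two acetyl-flanked OH groups free and gives a Cs-symmetric product.

Step 2
Reactants: 2
Product: 3, 5-hydroxy-7-(triisopropylsilyloxy)-4H-chromen-4-one
Conditions: t-BuOCH(NMe2)2 (3 equiv), toluene, 80 °C; concentrate; then 1 M aq HCl–THF, rt
Reagents that add atoms: Bredereck's reagent, CN(C)C(OC(C)(C)C)N(C)C (supplies C2 of the chromone)
Why: Enaminone formation at the acetyl CH3, then acid-promoted oxa-Michael/elimination of Me2NH (enaminone chromone synthesis); either of the two equivalent OH groups closes the ring, so the symmetry is broken without a regiochemical issue, and the reagent carries no methyl donor or small alkoxide that could O-methylate or desilylate.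

Step 3
Reactants: 4, 4-bromoresorcinol
Product: 5, 2-bromo-5-(triisopropylsilyloxy)phenol
Conditions: TIPSCl (1.0 equiv), imidazole (2.0 equiv), CH2Cl2, −20 → 0 °C
Reagents that add atoms: TIPSCl, CC(C)[Si](Cl)(C(C)C)C(C)C
Why: Sterically governed mono-silylation; the OH para to Br is unhindered, whereas the OH ortho to Br is shielded and less nucleophilic, so the bulky TIPSCl differentiates them (minor isomer and bis-ether are removed by chromatography).

Step 4
Reactants: 5; 6, 3-chloro-3-methylbut-1-yne
Product: 7, [4-bromo-3-(2-methylbut-3-yn-2-yloxy)phenoxy]triisopropylsilane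
Conditions: CuCl2·2H2O (1 mol %), DBU (1.5 equiv), MeCN, 0 °C → rt
Reagents that add atoms: 3-chloro-3-methylbut-1-yne (6), C#CC(C)(C)Cl
Why: Cu-catalysed propargylic etherification (via a copper allenylidene/acetylide) alkylates even hindered ortho-substituted phenols with the tertiary chloride; the aryl OTIPS is stable to DBU in MeCN.

Step 5
Reactants: 7
Product: 8, 8-bromo-2,2-dimethyl-5-(triisopropylsilyloxy)-2H-chromene
Conditions: PhNEt2, 160 °C, 2–4 h
Reagents that add atoms: none
Why: Aromatic propargyl Claisen rearrangement, then 1,5-H shift and oxa-6π electrocyclisation; the only free ortho position is the CH between the two oxygens (the other ortho carbon carries Br), so the pyran is fused with its oxygen next to C–Br and the silyloxy group on C5.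

Step 6 (key step)
Reactants: 8 (1.6 equiv); 3 (1.0 equiv)
Product: 9, (2S)-2-[2,2-dimethyl-5-(triisopropylsilyloxy)-2H-chromen-8-yl]-5-hydroxy-7-(triisopropylsilyloxy)chroman-4-one
Conditions: (a) 8, n-BuLi, THF, −78 °C; ZnCl2 (THF), −78 → 20 °C; (b) 3, NaH (1.05 equiv), THF, 0 °C, then TMSCl (3 equiv); (c) combine (a) and (b) with [RhCl(C2H4)2]2 (2.5 mol %)/(S)-BINAP (5.5 mol %), THF, 20 °C; (d) 1 M aq HCl–THF, 0 °C, 15 min
Reagents that add atoms: none retained (TMSCl, C[Si](C)(C)Cl, caps the 5-OH and the enolate transiently and is removed in (d))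
Why: Proposed new method: Rh(I)/BINAP-catalysed asymmetric 1,4-addition of an arylzinc chloride with TMSCl, applied to a chromone. The Ar–Rh(I) species adds across C2=C3 of the TMSCl-activated (benzopyrylium-like) pyranone on the face set by (S)-BINAP, the oxa-π-allyl rhodium is trapped as the 4-silyloxy-2H-chromene so retro-oxa-Michael ring opening cannot occur, and Rh–Cl transmetalates with ArZnCl. The closest known reactions are the Rh/BINAP ArZnCl–TMSCl additions to 4-quinolones and 2,3-dihydro-4-pyridones and the Rh-catalysed arylboronic acid additions to chromones (Hayashi–Miyaura type). The (S)-ligand is predicted to give 2S by analogy with its (S)-3-arylcyclohexanone sense; the sense must be confirmed on a model and (R)-BINAP used if it is opposite.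

Step 7
Reactants: 9
Product: 10, sanggenone H, (2S)-5,7-dihydroxy-2-(5-hydroxy-2,2-dimethyl-2H-chromen-8-yl)chroman-4-one
Conditions: TBAF (2.5 equiv)/AcOH (3 equiv), THF, 0 °C → rt; pH 5 work-up, silica or Sephadex LH-20
Reagents that add atoms: none
Why: Fluoride cleavage of both aryl silyl ethers; the acetic acid buffer keeps the 4′- and 7-phenols protonated, so the phenoxide-driven ring opening (quinone methide/chalcone) that racemises 4′-hydroxyflavanones is suppressed, and the chromene is untouched.

**Compound list**
1 | 2,4,6-trihydroxyacetophenone | CC(=O)c1c(O)cc(O)cc1O | starting material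
2 | 1-[2,6-dihydroxy-4-(triisopropylsilyloxy)phenyl]ethanone | CC(=O)c1c(O)cc(O[Si](C(C)C)(C(C)C)C(C)C)cc1O | intermediate
3 | 5-hydroxy-7-(triisopropylsilyloxy)-4H-chromen-4-one | O=c1ccoc2cc(O[Si](C(C)C)(C(C)C)C(C)C)cc(O)c12 | intermediate
4 | 4-bromoresorcinol | Oc1ccc(Br)c(O)c1 | starting material
5 | 2-bromo-5-(triisopropylsilyloxy)phenol | Oc1cc(O[Si](C(C)C)(C(C)C)C(C)C)ccc1Br | intermediate
6 | 3-chloro-3-methylbut-1-yne | C#CC(C)(C)Cl | starting material
7 | [4-bromo-3-(2-methylbut-3-yn-2-yloxy)phenoxy]triisopropylsilane | C#CC(C)(C)Oc1cc(O[Si](C(C)C)(C(C)C)C(C)C)ccc1Br | intermediate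
8 | 8-bromo-2,2-dimethyl-5-(triisopropylsilyloxy)-2H-chromene | CC1(C)C=Cc2c(O[Si](C(C)C)(C(C)C)C(C)C)ccc(Br)c2O1 | intermediate
9 | (2S)-2-[2,2-dimethyl-5-(triisopropylsilyloxy)-2H-chromen-8-yl]-5-hydroxy-7-(triisopropylsilyloxy)chroman-4-one | CC1(C)C=Cc2c(O[Si](C(C)C)(C(C)C)C(C)C)ccc([C@@H]3CC(=O)c4c(O)cc(O[Si](C(C)C)(C(C)C)C(C)C)cc4O3)c2O1 | intermediate
10 | sanggenone H | CC1(C)C=Cc2c(O)ccc([C@@H]3CC(=O)c4c(O)cc(O)cc4O3)c2O1 | target

**Totals**
Total steps: 7. Longest linear sequence: 5 (steps 3 → 4 → 5 → 6 → 7); convergent with the 2-step chromone branch.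

**Steps most likely to fail, with fallbacks**
1. Step 6 (reactivity of the doubly oxygenated chromone, the hindered ortho-alkoxy aryl, ee and absolute sense). Fallback: quench the aryllithium from 8 with B(OiPr)3 to the arylboronic acid and use the established Rh(I)/chiral diene boronic acid 1,4-addition in toluene–water on a 5,7-bis-O-protected chromone (one extra step, different nucleophile and catalyst manifold).
2. Step 3 (regioselectivity of mono-silylation of 4-bromoresorcinol). Fallback: start from 2,4-dihydroxybenzaldehyde, where the chelated 2-OH forces 4-O-silylation. The same propargylation/Claisen sequence gives 5-(TIPSO)-2,2-dimethyl-2H-chromene-8-carbaldehyde; Dakin oxidation, triflation and Miyaura borylation then give the 8-boronate for the boron-based addition.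
3. Step 2 (enaminone formation with two free phenols and a para-acyl aryl silyl ether). Fallback: build the pyranone differently: Friedel–Crafts acylation/cyclisation of phloroglucinol with 3-chloropropanoic acid to 5,7-dihydroxychroman-4-one, 7-O-silylation, then dehydrogenation (IBX or Pd(II)/O2) to chromone 3.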